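**Strategy**

Everything rests on disconnecting the bond between side-chain carbon C1′ and ring carbon C6 of the 2-methylbenzene-1,4-diol. It is made last by a homogentisate geranylgeranyltransferase (UbiA-family aromatic prenyltransferase), which in one operation C-alkylates unprotected homogentisic acid ortho to its C2 hydroxyl with (S)-5-hydroxygeranylgeranyl diphosphate and expels CO2, so that the ring methyl group is the remnant of a CH2CO2H group. The step exploits the benzene-1,4-diol ring whose C1 hydroxyl is flanked by C2–CH3 and C6–C1′, the native product pattern of this enzyme class. The C20 diphosphate is assembled from farnesal by a catalytic asymmetric vinylogous aldol reaction that sets C5′ and the 2′E alkene.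

Key step: step 7

Remark on the chemistry: the stereocentre of the target (C5′) is S (O > C6′ > C4′ > H).
Assumption: the C1=C2 geometry of silyl dienol ether 5 has no bearing on step 3 and is left undefined.
Assumption: the enzyme of step 7 is not a catalogue reagent; it is produced by heterologous expression and used as a membrane fraction.

**Route**

Step 1
Reactants: 1 (2E,6E)-farnesol
Product: 2 (2E,6E)-farnesal
Conditions: activated MnO2 (excess), CH2Cl2, rt
Reagents that add atoms: none
Why: Activated MnO2 oxidises the primary allylic alcohol to the enal under neutral heterogeneous conditions (allylic alcohol oxidation), which should leave the 2E geometry and the isolated trisubstituted alkenes untouched.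

Step 2
Reactants: 3 ethyl 3-methylbut-2-enoate
Product: 5 tert-butyl[(1-ethoxy-3-methylbuta-1,3-dien-1-yl)oxy]dimethylsilane, via lithium dienolate 4 (not isolated)
Conditions: LDA (commercial solution), THF, −78 °C; DMPU, TBSCl, −78 °C → rt; distillation
Reagents that add atoms: tert-butyldimethylsilyl chloride, CC(C)(C)[Si](C)(C)Cl
Why: LDA removes a γ-proton of the senecioate to give the extended lithium dienolate, which the silyl chloride traps on oxygen in the presence of DMPU (silyl ketene acetal formation).

Step 3
Reactants: 2 (2E,6E)-farnesal; 5 silyl dienol ether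
Product: 7 ethyl (2E,5S,6E,10E)-5-hydroxy-3,7,11,15-tetramethylhexadeca-2,6,10,14-tetraenoate, via trichlorosilyl ether 6 (not isolated)
Conditions: SiCl4, (S,S)-BINAM-derived bisphosphoramide (5 mol%), i-Pr2NEt (cat.), CH2Cl2, −78 °C; then sat. aq. NaHCO3
Reagents that add atoms: none
Why: The chiral bisphosphoramide turns SiCl4 into a cationic trichlorosilyl Lewis acid that binds the enal, and the dienol ether attacks the carbonyl through its terminal γ-carbon in an open transition state (catalytic asymmetric vinylogous Mukaiyama aldol reaction), which should give the 1,2-adduct as the (E)-enoate; C5 is set by catalyst control, the catalyst enantiomer being the one that directs attack to the Si face of the aldehyde (expected to be S,S on the facial model of this catalyst family, to be confirmed by Mosher ester analysis of 7).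

Step 4
Reactants: 7 hydroxy ester
Product: 8 (2E,5S,6E,10E)-3,7,11,15-tetramethylhexadeca-2,6,10,14-tetraene-1,5-diol
Conditions: DIBAL-H (3.5 equiv), CH2Cl2, −78 °C; aq. Rochelle salt
Reagents that add atoms: none
Why: DIBAL-H reduces the α,β-unsaturated ester by 1,2-hydride delivery to the allylic alcohol without conjugate reduction (ester reduction), the C5 aluminium alkoxide being inert and the E geometry excluding lactonisation.

Step 5
Reactants: 8 diol
Product: 10 (2E,5S,6E,10E)-1-chloro-3,7,11,15-tetramethylhexadeca-2,6,10,14-tetraen-5-ol, via primary allylic mesylate 9 (not isolated)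
Conditions: MsCl (1.05 equiv), 2,4,6-collidine, LiCl, DMF, 0 °C
Reagents that add atoms: lithium chloride, [Li+].[Cl-] (chloride source; methanesulfonyl chloride, CS(=O)(=O)Cl, supplies the leaving group and further chloride)
Why: The unhindered primary allylic hydroxyl should be sulfonylated much faster than the secondary one flanked by C4H2 and the trisubstituted C6=C7 alkene, and chloride displaces the primary allylic mesylate by SN2 without allylic transposition, while the collidine buffer protects the acid-sensitive C5 allylic alcohol (chemoselective chlorination of an allylic alcohol via its mesylate).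

Step 6
Reactants: 10 chloro alcohol
Product: 11 (2E,5S,6E,10E)-5-hydroxy-3,7,11,15-tetramethylhexadeca-2,6,10,14-tetraen-1-yl diphosphate, triammonium salt
Conditions: (n-Bu4N)3HP2O7 (2 equiv), MeCN, rt; Dowex 50WX8 (NH4+ form), aq. NH4HCO3/i-PrOH; lyophilisation, cellulose chromatography
Reagents that add atoms: tris(tetrabutylammonium) hydrogen diphosphate, CCCC[N+](CCCC)(CCCC)CCCC.CCCC[N+](CCCC)(CCCC)CCCC.CCCC[N+](CCCC)(CCCC)CCCC.OP(=O)([O-])OP(=O)([O-])[O-]; ammonium hydrogencarbonate, [NH4+].OC([O-])=O
Why: The diphosphate anion displaces the primary allylic chloride by SN2 in acetonitrile (pyrophosphate displacement of an allylic halide), a reaction type that tolerates a free hydroxyl elsewhere in the chain, and the 2E geometry keeps O5 from reaching C1 so that no cyclic ether should form.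

Step 7
Reactants: 11 (S)-5-hydroxygeranylgeranyl diphosphate triammonium salt; 12 homogentisic acid
Product: 13 2-[(2E,5S,6E,10E)-5-hydroxy-3,7,11,15-tetramethylhexadeca-2,6,10,14-tetraen-1-yl]-6-methylbenzene-1,4-diol
Conditions: recombinant homogentisate geranylgeranyltransferase (UbiA-type, membrane fraction), MgCl2, DTT, sodium ascorbate, Tris-HCl pH 7.6, 30 °C, Ar, dark; EtOAc extraction
Reagents that add atoms: none
Why: The enzyme ionises the allylic diphosphate of 11 with Mg2+ held by its aspartate-rich motifs, and the allyl cation is captured at its primary terminus C1′ by the ring carbon of bound homogentisate that lies ortho to the C2 hydroxyl and meta to the CH2CO2H group, an enzymatic Friedel–Crafts alkylation. In the same active site the acetic acid side chain loses CO2, plausibly through a keto tautomer of the hydroquinone in which it is a vinylogous β-keto acid, and so ends as the C2 methyl group. The closest known reaction is the native condensation of homogentisate with geranylgeranyl diphosphate to 2-methyl-6-geranylgeranylbenzene-1,4-diol in tocotrienol biosynthesis, run here with a donor that carries one extra hydroxyl at C5′. No ring is closed and no stereocentre is formed; C5′ (S) is remote from the reacting allyl unit and should be carried through unchanged, and the 2′E geometry should be retained because the bound cation is attacked before it can rotate. The step needs C- over O-alkylation, one of three free ring positions, C1′ over C3′ attack and mono-alkylation, all secured by the fixed placement of both substrates in the active site. The open point is whether the chain tunnel accepts the C5′ hydroxyl, so geranylgeranyl-, phytyl- and solanesyl-transferring homologues would be screened.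

**Compound list**

1 | (2E,6E)-farnesol, (2E,6E)-3,7,11-trimethyldodeca-2,6,10-trien-1-ol | CC(C)=CCC/C(C)=C/CC/C(C)=C/CO | starting material
2 | (2E,6E)-farnesal, (2E,6E)-3,7,11-trimethyldodeca-2,6,10-trienal | CC(C)=CCC/C(C)=C/CC/C(C)=C/C=O | intermediate
3 | ethyl 3-methylbut-2-enoate | CCOC(=O)C=C(C)C | starting material
4 | lithium dienolate of 3, lithium 1-ethoxy-3-methylbuta-1,3-dien-1-olate | [Li+].CCOC([O-])=CC(C)=C | intermediate
5 | tert-butyl[(1-ethoxy-3-methylbuta-1,3-dien-1-yl)oxy]dimethylsilane | CCOC(O[Si](C)(C)C(C)(C)C)=CC(C)=C | intermediate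
6 | ethyl (2E,5S,6E,10E)-3,7,11,15-tetramethyl-5-(trichlorosilyloxy)hexadeca-2,6,10,14-tetraenoate | CC(C)=CCC/C(C)=C/CC/C(C)=C/[C@@H](O[Si](Cl)(Cl)Cl)C/C(C)=C/C(=O)OCC | intermediate
7 | ethyl (2E,5S,6E,10E)-5-hydroxy-3,7,11,15-tetramethylhexadeca-2,6,10,14-tetraenoate | CC(C)=CCC/C(C)=C/CC/C(C)=C/[C@@H](O)C/C(C)=C/C(=O)OCC | intermediate
8 | (2E,5S,6E,10E)-3,7,11,15-tetramethylhexadeca-2,6,10,14-tetraene-1,5-diol | CC(C)=CCC/C(C)=C/CC/C(C)=C/[C@@H](O)C/C(C)=C/CO | intermediate
9 | (2E,5S,6E,10E)-5-hydroxy-3,7,11,15-tetramethylhexadeca-2,6,10,14-tetraen-1-yl methanesulfonate | CC(C)=CCC/C(C)=C/CC/C(C)=C/[C@@H](O)C/C(C)=C/COS(C)(=O)=O | intermediate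
10 | (2E,5S,6E,10E)-1-chloro-3,7,11,15-tetramethylhexadeca-2,6,10,14-tetraen-5-ol | CC(C)=CCC/C(C)=C/CC/C(C)=C/[C@@H](O)C/C(C)=C/CCl | intermediate
11 | (2E,5S,6E,10E)-5-hydroxy-3,7,11,15-tetramethylhexadeca-2,6,10,14-tetraen-1-yl diphosphate, triammonium salt | CC(C)=CCC/C(C)=C/CC/C(C)=C/[C@@H](O)C/C(C)=C/COP(=O)([O-])OP(=O)([O-])[O-].[NH4+].[NH4+].[NH4+] | intermediate
12 | homogentisic acid, (2,5-dihydroxyphenyl)acetic acid | OC(=O)Cc1cc(O)ccc1O | starting material
13 | 2-[(2E,5S,6E,10E)-5-hydroxy-3,7,11,15-tetramethylhexadeca-2,6,10,14-tetraen-1-yl]-6-methylbenzene-1,4-diol | CC(C)=CCC/C(C)=C/CC/C(C)=C/[C@@H](O)C/C(C)=C/Cc1cc(O)cc(C)c1O | target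

**Count**

Total steps: 7. Longest linear sequence: 6 (steps 1, 3, 4, 5, 6, 7 from farnesol; step 2 is a one-step branch).

**Steps most likely to fail**

Step 7. The hydroxylated donor may not turn over, either because the C5′ hydroxyl is not accommodated in the chain tunnel or because phosphatases of the membrane preparation hydrolyse the diphosphate faster than it is transferred. The fallback is an aryl cuprate allylation; it sets out from 10 and comes back at 13.
- Chloro alcohol 10 is silylated (TBSOTf, 2,6-lutidine, CH2Cl2, −78 °C) to (2E,5S,6E,10E)-5-(tert-butyldimethylsilyloxy)-1-chloro-3,7,11,15-tetramethylhexadeca-2,6,10,14-tetraene F1.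
- Commercial 4-methoxy-2-methylphenol (COc1ccc(O)c(C)c1) is brominated at the only free position ortho to the hydroxyl (NBS, CH2Cl2, 0 °C) to 2-bromo-4-methoxy-6-methylphenol F2, then O-methylated (MeI, K2CO3, acetone) to 1-bromo-2,5-dimethoxy-3-methylbenzene F3.
- Bromine–lithium exchange on F3 (n-BuLi, THF, −78 °C), transmetalation with CuBr·SMe2 and SN2 allylation of the aryl cuprate with F1 should give 1-[(2E,5S,6E,10E)-5-(tert-butyldimethylsilyloxy)-3,7,11,15-tetramethylhexadeca-2,6,10,14-tetraen-1-yl]-2,5-dimethoxy-3-methylbenzene F4, with the 2′E geometry retained.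
- TBAF (THF) frees (2E,5S,6E,10E)-1-(2,5-dimethoxy-3-methylphenyl)-3,7,11,15-tetramethylhexadeca-2,6,10,14-tetraen-5-ol F5.
- CAN (MeCN/H2O, 0 °C) oxidises the dimethoxyarene to 2-[(2E,5S,6E,10E)-5-hydroxy-3,7,11,15-tetramethylhexadeca-2,6,10,14-tetraen-1-yl]-6-methylcyclohexa-2,5-diene-1,4-dione F6, and Na2S2O4 (Et2O/H2O) reduces the quinone to 13.

Step 3. Enantiofacial control on a β,β-disubstituted enal may be insufficient, the E/Z ratio at C2=C3 may erode (the Z ester would lactonise), or adventitious HCl may cyclise the polyene. The fallback changes the disconnection to C3–C4 alkyne chemistry; it sets out from 2 and comes back at 8.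
- Farnesal 2 is propargylated with allenylboronic acid pinacol ester under chiral phosphoric acid catalysis (TRIP, the enantiomer that gives the S carbinol, toluene, −20 °C) to (4S,5E,9E)-6,10,14-trimethylpentadeca-5,9,13-trien-1-yn-4-ol F7.
- Zirconium-catalysed methylalumination of the terminal alkyne (Me3Al, cat. Cp2ZrCl2, CH2Cl2; Negishi carboalumination, syn addition) and trapping of the alkenylalane with paraformaldehyde should give diol 8, with the 2E alkene fixed by the syn-carbometalation.

Step 5. The secondary allylic hydroxyl may also be sulfonylated and ionise, leading to double chlorination, allylic transposition or elimination to a diene. The fallback masks that hydroxyl before the reduction; it sets out from 7 and comes back at 10.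
- Ester 7 is silylated (TESCl, imidazole, CH2Cl2) to ethyl (2E,5S,6E,10E)-3,7,11,15-tetramethyl-5-(triethylsilyloxy)hexadeca-2,6,10,14-tetraenoate F8.
- DIBAL-H (CH2Cl2, −78 °C) gives (2E,5S,6E,10E)-3,7,11,15-tetramethyl-5-(triethylsilyloxy)hexadeca-2,6,10,14-tetraen-1-ol F9.
- Corey–Kim chlorination (NCS, Me2S, CH2Cl2, −40 → 0 °C) gives (2E,5S,6E,10E)-1-chloro-3,7,11,15-tetramethyl-5-(triethylsilyloxy)hexadeca-2,6,10,14-tetraene F10.
- Buffered HF·pyridine (pyridine, THF, 0 °C) removes the silyl group to give 10.

**Further compounds**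

F1 | step 7 | (2E,5S,6E,10E)-5-(tert-butyldimethylsilyloxy)-1-chloro-3,7,11,15-tetramethylhexadeca-2,6,10,14-tetraene | CC(C)=CCC/C(C)=C/CC/C(C)=C/[C@@H](O[Si](C)(C)C(C)(C)C)C/C(C)=C/CCl
F2 | step 7 | 2-bromo-4-methoxy-6-methylphenol | COc1cc(C)c(O)c(Br)c1
F3 | step 7 | 1-bromo-2,5-dimethoxy-3-methylbenzene | COc1cc(C)c(OC)c(Br)c1
F4 | step 7 | 1-[(2E,5S,6E,10E)-5-(tert-butyldimethylsilyloxy)-3,7,11,15-tetramethylhexadeca-2,6,10,14-tetraen-1-yl]-2,5-dimethoxy-3-methylbenzene | CC(C)=CCC/C(C)=C/CC/C(C)=C/[C@@H](O[Si](C)(C)C(C)(C)C)C/C(C)=C/Cc1cc(OC)cc(C)c1OC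
F5 | step 7 | (2E,5S,6E,10E)-1-(2,5-dimethoxy-3-methylphenyl)-3,7,11,15-tetramethylhexadeca-2,6,10,14-tetraen-5-ol | CC(C)=CCC/C(C)=C/CC/C(C)=C/[C@@H](O)C/C(C)=C/Cc1cc(OC)cc(C)c1OC
F6 | step 7 | 2-[(2E,5S,6E,10E)-5-hydroxy-3,7,11,15-tetramethylhexadeca-2,6,10,14-tetraen-1-yl]-6-methylcyclohexa-2,5-diene-1,4-dione | CC(C)=CCC/C(C)=C/CC/C(C)=C/[C@@H](O)C/C(C)=C/CC1=CC(=O)C=C(C)C1=O
F7 | step 3 | (4S,5E,9E)-6,10,14-trimethylpentadeca-5,9,13-trien-1-yn-4-ol | CC(C)=CCC/C(C)=C/CC/C(C)=C/[C@@H](O)CC#C
F8 | step 5 | ethyl (2E,5S,6E,10E)-3,7,11,15-tetramethyl-5-(triethylsilyloxy)hexadeca-2,6,10,14-tetraenoate | CC(C)=CCC/C(C)=C/CC/C(C)=C/[C@@H](O[Si](CC)(CC)CC)C/C(C)=C/C(=O)OCC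
F9 | step 5 | (2E,5S,6E,10E)-3,7,11,15-tetramethyl-5-(triethylsilyloxy)hexadeca-2,6,10,14-tetraen-1-ol | CC(C)=CCC/C(C)=C/CC/C(C)=C/[C@@H](O[Si](CC)(CC)CC)C/C(C)=C/CO
F10 | step 5 | (2E,5S,6E,10E)-1-chloro-3,7,11,15-tetramethyl-5-(triethylsilyloxy)hexadeca-2,6,10,14-tetraene | CC(C)=CCC/C(C)=C/CC/C(C)=C/[C@@H](O[Si](CC)(CC)CC)C/C(C)=C/CCl
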